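**The clock.** The closed vessel carries a clock that I can read without any model, and that clock is D. In the gamma run D falls from 46.0 % at 1.00 h to 9.6 % at 3.00 h, so I take 0.885 h as the D half-life, the time in which first-order loss halves D. The epsilon run, charged with 0.040 M against 0.010 M, reads 45.3 % and 9.7 % at those times, so I carry the same clock to the flask.

| flask | D | Q | Z | remark | time |
|---|---|---|---|---|---|
| gamma | 0.010 M | 1.5 equiv | 6 mM | run made earlier |  |
| epsilon | 0.040 M | 1.5 equiv | 6 mM | run made earlier |  |
| flask | 0.020 M | 1.50 equiv | 6.00 mM |  | 8.0 h |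

- gamma (time / h: L / %, D / %): 0.667: 4.1, 59.1; 1.00: 7.6, 46.0; 2.00: 13.8, 20.8; 3.00: 15.6, 9.6; 5.00: 12.9, 2.1; 8.00: 6.5, 0
- epsilon (time / h: L / %, D / %): 0.667: 13.2, 59.7; 1.00: 20.1, 45.3; 2.00: 30.3, 21.5; 3.00: 28.3, 9.7; 5.00: 15.7, 1.4; 8.00: 5.4, 0.4

(each reading ± 0.3 percentage points)

- when, up to 8.0 h, the flask holds most L
- the amount of L, in percent of the D charged, at that time

**Counting peaks.** The highest L reading in gamma is 15.6 % at 3.00 h, which is 3.39 half-lives, and in epsilon it is 30.3 % at 2.00 h, which is 2.26. The 0.020 M of the flask is the geometric mean of those two charges, with Q in the same equivalents and Z the same, so I take geometric means too: 2.77 half-lives, or 2.45 h, and 21.7 %.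

**Weak link.** That count leans on an epsilon peak read from a coarse grid, and 28.3 % at 3.00 h stands nearer the top reading than 20.1 % at 1.00 h does, so I place the top of the epsilon readings past 2.00 h. A parabola through those 3 readings puts it at 2.34 h and 31.0 %; the gamma readings are unevenly spaced around their top, so I leave that peak as read. I commit to 2.99 half-lives, which is 2.65 h, and 22.0 %.

**The forecast.** The forecast gives 2.7 h (2.3 h to 3.1 h) and 21.5 % (19.8 % to 23.2 %), saying "so I interpolate".

**What stands.** The flask peaks at 2.60 h with 23.4 %, beside my 2.65 h and a height 1.4 percentage points above mine; 2.94 half-lives leave 13.1 % of D, and the flask holds 13.1 %.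

    L → X (k = 0.0110 min⁻¹)
    Q + Z → J (k = 0.830 L mol⁻¹ min⁻¹)
    Q + E → L (k = 0.450 L mol⁻¹ min⁻¹)
    D → E (k = 0.0130 min⁻¹)

**Two clocks.** With Q as charged, E has a half-life of 0.86 h under Q + E, close to the 0.885 h of D, but at 8.00 h that half-life is 3.7 h, longer than the D half-life, and the flask then holds E at 14.4 % beside D at 0.195 %. In the neighbour flask with 0.600 equiv of Q, D at that time stands at 0.195 %, and 9.04 half-lives give 0.190 %.

The numbers in the tables stem from a simulated flask on assumed constants; scatter was added.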